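All runs are calculated for an exercise, noise included.

The amounts struck me first when you asked for a quick number on the spring flask and guessed that it was merely slow: 20 mM of starting material and 40.0 mM of coupling partner stood against 0.400 mM of capture agent and 100 µM of free catalyst.

| setting | spring | autumn | flask |
|---|---|---|---|
| starting material | 20 mM | 20 mM | 20 mM |
| coupling partner | 40 mM | 40 mM | 40.0 mM |
| capture agent | 0.40 mM | 0.40 mM | 0.400 mM |
| free catalyst | 100 µM | 100 µM | 100 µM |
| temperature | 50 °C | 56 °C | 50 °C |
| remark | the very flask that is asked about, followed so far | run made earlier |  |
| time |  |  | 2.5 d |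

| run | time / h | product / % |
|---|---|---|
| spring | 3.00 | 1 |
| spring | 10.0 | 6 |
| spring | 15.0 | 10 |
| spring | 25.0 | 11 |
| spring | 40.0 | 9 |
| spring | 50.0 | 13 |
| spring | 60.0 | 12 |
| autumn | 3.00 | 5 |
| autumn | 10.0 | 8 |
| autumn | 15.0 | 14 |
| autumn | 25.0 | 13 |
| autumn | 40.0 | 15 |
| autumn | 50.0 | 15 |
| autumn | 60.0 | 16 |

(scatter of a reading: 1.5 percentage points)

- ash: at 2.5 d add coupling partner, 50.0% of the amount charged, then wait 20 h
- elm: at 2.5 d raise the temperature by 20 K, then wait 20 h
- maple: at 2.5 d take out 90% of the product then present, then wait 20 h
- oak: change nothing and wait 20 h more
- alder: at 2.5 d add free catalyst, 100% of the amount charged, then wait 20 h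

- product taken out counts as made
- the numbers in the tables scatter by 1.5 percentage points (one standard deviation)
- additions bring no volume worth counting

- product, in percent of the starting material first charged, at 2.5 d
- the remedy with the largest gain of product, or "none" below 2 percentage points (ash / elm / maple / oak / alder / none)
- product present, with what was taken out counted in, in percent of the starting material first charged, after elm
- product present, with what was taken out counted in, in percent of the starting material first charged, after maple

I did not read the spring flask as slow. From 25.0 h on, its readings lay between 9% and 13%, with a scatter of 1.5 percentage points, so I took their mean, 11.2%, as my number for now.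

I then wrote the balance of the smallest charge, the free catalyst. My assumption was that each catalyst is lost by taking up one capture agent, which would use a quarter of the capture agent charged. The readings do not exclude an equilibrium, but I committed to this loss. The quantity I reckoned with was then the turnover number N, the product made per free catalyst charged before the flask stops: 22.5 as read from the spring flask, and 29.5 as read from the autumn run at 56 °C.

On this reckoning, fresh catalyst should restart the spring flask. Alder should gain 11 points, and 20 h should suffice, since the first charge had given 10% by 15.0 h. I expected ash, elm, maple and oak each to stay under 2 points, leaving elm and maple near 11.2%.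

The forecast differed from my reckoning, giving 11.5% for now, elm as best, 24% after elm and 19.5% after maple, on this ground: “A plateau that rises with temperature fits best with a reversible, mildly endothermic coupling”.

The flask gave 11.4% at 2.5 d, with alder best at a gain of 11 points, 11.7% after elm and 11.5% after maple.

    starting material + free catalyst → catalyst intermediate A (k = 680 M⁻¹ h⁻¹, Ea = 63.0 kJ mol⁻¹)
    coupling partner + catalyst intermediate A ⇌ catalyst intermediate B (K = 45.0 M⁻¹, k = 420 M⁻¹ h⁻¹, Ea = 45.0 kJ mol⁻¹, ΔH = −75.0 kJ mol⁻¹)
    catalyst intermediate B → catalyst intermediate C (k = 19.0 h⁻¹, Ea = 99.0 kJ mol⁻¹)
    catalyst intermediate C → free catalyst + product (k = 3.60 h⁻¹, Ea = 106 kJ mol⁻¹)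
    capture agent + catalyst intermediate C → trapped intermediate (k = 450 M⁻¹ h⁻¹, Ea = 68.0 kJ mol⁻¹)
    (constants at 50 °C)

In the flask at 60.0 h, the trapped intermediate held 99.1% of the catalyst charged, while 75% of the capture agent remained. Taking N as inversely proportional to the capture agent charged, with the other charges held, the same recipe with 0.24 mM of capture agent should reach an N of 37.5, which means 18.8% product. That neighbouring flask gave 19.3% at 2.5 d.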